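**Plan**

- The target has no stereocentres: two quinone rings joined by a (CH2)13 chain. Ring A (C1=O, C2–OMe, C3–Me, C4=O, C5–OH, C6–chain) is the monomethyl ether of ring B (2,5-dihydroxy-3-methyl-1,4-benzoquinone carrying the chain at C6).
- The retrosynthesis first removes three C–O bonds: the hydroxyl at C5 of ring A and the two oxygens on the ring B carbons that flank the chain carbon. This leaves a 2-methoxy-3-methyl-6-alkylquinone and a 2-methyl-5-alkylresorcinol.
- Ring A is then cut at C1–C6 and unfolded to a cyclobutenone. C1(=O), C2(OMe), C3(Me) and C4(=O) form the four-carbon array of a 2-methoxy-3-methylcyclobutenone from dimethyl squarate; C5 and the chain-bearing C6 are the two carbons of a terminal alkyne.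
- Further cuts: alkyne–carbinol C–C (acetylide addition), ring–CH3 (methyllithium), ArCH=CH (Wittig) and CH2–C≡C (acetylide alkylation).
- Forward: the aryl phosphonium salt and the alkynal are joined; the enyne is added to dimethyl squarate; methyl is introduced with carbonyl transposition; thermolysis closes ring A, the only ring formed. Hydrogenation, oxidation of the resorcinol and double acetoxylation then complete ring B and the ring A hydroxyl.
- Stereochemistry: nothing has to be set; the racemic cyclobutene carbinol and the alkene geometry are erased in steps 9 and 10.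

Key step: step 9

Remark: the Wittig step is expected to give both alkene geometries, so 9 and 11–19 are carried as E/Z mixtures and drawn without alkene geometry, and all cyclobutene carbinols are racemic; neither element reaches the target.

**Step 1**
Reactants: 1 3,5-dihydroxy-4-methylbenzoic acid
Product: 2 benzyl 3,5-bis(benzyloxy)-4-methylbenzoate
Conditions: BnBr (3.3 equiv), K2CO3, DMF, 60 °C
Reagents that add atoms: benzyl bromide, BrCc1ccccc1
Why: Williamson O-alkylation of both phenols together with alkylation of the carboxylate should give the tribenzyl compound in one operation.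

**Step 2**
Reactants: 2 benzyl 3,5-bis(benzyloxy)-4-methylbenzoate
Product: 3 [3,5-bis(benzyloxy)-4-methylphenyl]methanol
Conditions: LiAlH4, THF, 0 °C to rt
Reagents that add atoms: none
Why: Hydride reduction of the benzyl ester gives the primary benzylic alcohol and leaves the aryl benzyl ethers untouched.

**Step 3**
Reactants: 3 [3,5-bis(benzyloxy)-4-methylphenyl]methanol
Product: 4 {[3,5-bis(benzyloxy)-4-methylphenyl]methyl}(triphenyl)phosphonium bromide
Conditions: PPh3·HBr, MeCN, reflux
Reagents that add atoms: triphenylphosphine hydrobromide, [Br-].[PH+](c1ccccc1)(c1ccccc1)c1ccccc1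
Why: Benzylic alcohols are converted directly into benzyltriphenylphosphonium bromides by this reagent (acid-activated nucleophilic substitution), which saves a separate bromination.

**Step 4**
Reactants: 5 12-bromododecan-1-ol
Product: 6 tetradec-13-yn-1-ol
Conditions: LiC≡CH·H2NCH2CH2NH2 (3 equiv), DMSO, 0 °C to rt
Reagents that add atoms: lithium acetylide–ethylenediamine complex, [Li]C#C.NCCN
Why: SN2 alkylation of lithium acetylide by the primary bromide in DMSO; one equivalent of reagent is used up by the hydroxyl, whose lithium alkoxide is a much poorer nucleophile than the acetylide.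

**Step 5**
Reactants: 6 tetradec-13-yn-1-ol
Product: 7 tetradec-13-ynal
Conditions: Dess–Martin periodinane, CH2Cl2, 0 °C to rt
Reagents that add atoms: none
Why: Dess–Martin oxidation stops at the aldehyde and tolerates the terminal alkyne.

**Step 6**
Reactants: 4 {[3,5-bis(benzyloxy)-4-methylphenyl]methyl}(triphenyl)phosphonium bromide; 7 tetradec-13-ynal
Product: 9 1,3-bis(benzyloxy)-2-methyl-5-(pentadec-1-en-14-yn-1-yl)benzene (E/Z mixture), via phosphonium ylide 8 (not isolated)
Conditions: NaN(SiMe3)2, THF, −78 to 0 °C; then 7, −78 °C to rt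
Reagents that add atoms: none
Why: Wittig olefination of the semi-stabilised benzylic ylide joins the aryl fragment to the chain; the ylide is too weakly basic to deprotonate the terminal alkyne, and the alkene geometry is irrelevant because step 10 saturates the bond.

**Step 7**
Reactants: 9 1,3-bis(benzyloxy)-2-methyl-5-(pentadec-1-en-14-yn-1-yl)benzene; 10 dimethyl squarate
Product: 13 4-[15-(3,5-bis(benzyloxy)-4-methylphenyl)pentadec-14-en-1-yn-1-yl]-2,3-dimethoxy-4-[(trimethylsilyl)oxy]cyclobut-2-en-1-one (racemic), via lithium acetylide 11 (not isolated), via lithium alkoxide adduct 12 (not isolated)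
Conditions: n-BuLi, THF, −78 °C; then 10, −78 °C; then Me3SiCl, −78 to 0 °C
Reagents that add atoms: chlorotrimethylsilane, C[Si](C)(C)Cl
Why: 1,2-Addition of a lithium acetylide to one carbonyl of dimethyl squarate is the standard entry to 4-alkynyl-4-oxycyclobutenones, and O-silylation in the same flask blocks this oxygen for step 8; the new carbinol centre is formed racemic and disappears in step 9.

**Step 8**
Reactants: 13 4-[15-(3,5-bis(benzyloxy)-4-methylphenyl)pentadec-14-en-1-yn-1-yl]-2,3-dimethoxy-4-[(trimethylsilyl)oxy]cyclobut-2-en-1-one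
Product: 17 4-[15-(3,5-bis(benzyloxy)-4-methylphenyl)pentadec-14-en-1-yn-1-yl]-4-hydroxy-2-methoxy-3-methylcyclobut-2-en-1-one (racemic), via lithium carbinolate 14 (not isolated), via carbinol trifluoroacetate 15 (not isolated), via transposed silyl ether 16 (not isolated)
Conditions: MeLi, THF, −78 °C; (CF3CO)2O, −78 °C; then 1 M HCl, THF/MeOH, 0 °C
Reagents that add atoms: methyllithium, [Li]C; water, O
Why: Methyllithium adds 1,2 to the vinylogous ester carbonyl, the new alkoxide is activated as its trifluoroacetate and ionises to a methoxy-stabilised cyclobutenyl cation that is hydrolysed at its far end with loss of methanol (Stork–Danheiser-type 1,3-carbonyl transposition), which puts the methyl next to the silylated carbinol carbon and the carbonyl next to the methoxy carbon, and dilute acid then frees the tertiary alcohol; the configuration of the transient methyl carbinol does not matter.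

**Step 9**
Reactants: 17 4-[15-(3,5-bis(benzyloxy)-4-methylphenyl)pentadec-14-en-1-yn-1-yl]-4-hydroxy-2-methoxy-3-methylcyclobut-2-en-1-one
Product: 19 2-methoxy-3-methyl-6-[13-(3,5-bis(benzyloxy)-4-methylphenyl)tridec-12-en-1-yl]-1,4-benzoquinone, via vinylketene 18 (not isolated)
Conditions: p-xylene (0.01 M, degassed), 138 °C
Reagents that add atoms: none
Why: Heating should open the cyclobutenone C1–C4 bond in a four-electron conrotatory electrocyclic reaction with the hydroxyl rotating outward, which gives vinylketene 18 with the alkyne held cis to the ketene. The ketene carbon then bonds to the distal, chain-bearing alkyne carbon in a 6-endo-dig closure that forms ring A as a diradical, with a σ-radical on the former proximal alkyne carbon and an oxygen-centred radical on the former ketene oxygen. Transfer of the hydroxyl hydrogen to the neighbouring carbon radical collapses this species to the para-quinone; the closest known reaction is the Moore rearrangement of 4-alkynyl-4-hydroxycyclobutenones to benzoquinones. No stereocentre is formed and the racemic carbinol centre disappears. The step needs 6-endo over 5-exo closure, which the alkyl (not radical-stabilising) substituent on the alkyne terminus favours, and it needs the methoxy carbon next to the ketene-derived carbonyl, which is fixed by the constitution of 17 from step 8.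

**Step 10**
Reactants: 19 2-methoxy-3-methyl-6-[13-(3,5-bis(benzyloxy)-4-methylphenyl)tridec-12-en-1-yl]-1,4-benzoquinone
Product: 20 2-methoxy-3-methyl-6-[13-(3,5-dihydroxy-4-methylphenyl)tridecyl]benzene-1,4-diol
Conditions: H2 (1 atm), 10% Pd/C, EtOAc/EtOH, rt; filtered and kept under argon
Reagents that add atoms: none
Why: Catalytic hydrogenation over Pd/C should saturate the styrenyl alkene, hydrogenolyse both benzyl ethers and reduce the quinone to the hydroquinone in one operation, the last change being reversed in step 11.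

**Step 11**
Reactants: 20 2-methoxy-3-methyl-6-[13-(3,5-dihydroxy-4-methylphenyl)tridecyl]benzene-1,4-diol
Product: 21 2-hydroxy-3-methyl-6-[13-(5-methoxy-4-methyl-3,6-dioxocyclohexa-1,4-dien-1-yl)tridecyl]-1,4-benzoquinone
Conditions: (KO3S)2NO (excess), KH2PO4 buffer, acetone/H2O, 0 °C to rt
Reagents that add atoms: potassium nitrosodisulfonate, [K+].[K+].[O]N(S(=O)(=O)[O-])S(=O)(=O)[O-]
Why: Teuber oxidation returns hydroquinone ring A to the quinone and oxidises resorcinol ring B at the free carbon para to one hydroxyl to the 2-hydroxy-1,4-benzoquinone; the two free positions of ring B are equivalent, so one product is expected.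

**Step 12**
Reactants: 21 2-hydroxy-3-methyl-6-[13-(5-methoxy-4-methyl-3,6-dioxocyclohexa-1,4-dien-1-yl)tridecyl]-1,4-benzoquinone
Product: 22 3-[13-(2,3,5,6-tetraacetoxy-4-methylphenyl)tridecyl]-5-methoxy-6-methylbenzene-1,2,4-triyl triacetate
Conditions: Ac2O, H2SO4 (cat.), 0 °C to rt
Reagents that add atoms: acetic anhydride, CC(=O)OC(C)=O
Why: Thiele–Winter acetoxylation, in which acid-promoted conjugate addition of acetic acid, enolisation and peracetylation install the missing oxygen on each quinone; the site is fixed because each ring has a single unsubstituted carbon, and this carbon is conjugate to the more electrophilic carbonyl (not the vinylogous ester one).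

**Step 13**
Reactants: 22 3-[13-(2,3,5,6-tetraacetoxy-4-methylphenyl)tridecyl]-5-methoxy-6-methylbenzene-1,2,4-triyl triacetate
Product: 24 2,5-dihydroxy-3-[13-(2-hydroxy-5-methoxy-4-methyl-3,6-dioxocyclohexa-1,4-dien-1-yl)tridecyl]-6-methyl-1,4-benzoquinone (CNP0107579.0), via heptahydroxy leuco compound 23 (not isolated)
Conditions: K2CO3, MeOH (degassed), rt; then air; then 1 M HCl
Reagents that add atoms: none
Why: Carbonate-mediated transesterification of the aryl acetates frees the polyhydroxyarenes, which autoxidise in air to the hydroxy-para-quinones; methoxide is the only nucleophile present, so exchange at the ring A methyl ether is degenerate.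

**Compound list**

1 | 3,5-dihydroxy-4-methylbenzoic acid | Cc1c(O)cc(cc1O)C(=O)O | starting material
2 | benzyl 3,5-bis(benzyloxy)-4-methylbenzoate | Cc1c(OCc2ccccc2)cc(cc1OCc2ccccc2)C(=O)OCc2ccccc2 | intermediate
3 | [3,5-bis(benzyloxy)-4-methylphenyl]methanol | Cc1c(OCc2ccccc2)cc(CO)cc1OCc2ccccc2 | intermediate
4 | {[3,5-bis(benzyloxy)-4-methylphenyl]methyl}(triphenyl)phosphonium bromide | [Br-].Cc1c(OCc2ccccc2)cc(C[P+](c2ccccc2)(c2ccccc2)c2ccccc2)cc1OCc2ccccc2 | intermediate
5 | 12-bromododecan-1-ol | OCCCCCCCCCCCCBr | starting material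
6 | tetradec-13-yn-1-ol | OCCCCCCCCCCCCC#C | intermediate
7 | tetradec-13-ynal | O=CCCCCCCCCCCCC#C | intermediate
8 | [3,5-bis(benzyloxy)-4-methylbenzylidene](triphenyl)phosphorane | Cc1c(OCc2ccccc2)cc(C=P(c2ccccc2)(c2ccccc2)c2ccccc2)cc1OCc2ccccc2 | intermediate (not isolated)
9 | 1,3-bis(benzyloxy)-2-methyl-5-(pentadec-1-en-14-yn-1-yl)benzene, E/Z mixture | C#CCCCCCCCCCCCC=Cc1cc(OCc2ccccc2)c(C)c(OCc2ccccc2)c1 | intermediate
10 | dimethyl squarate (3,4-dimethoxycyclobut-3-ene-1,2-dione) | COC1=C(OC)C(=O)C1=O | starting material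
11 | [15-(3,5-bis(benzyloxy)-4-methylphenyl)pentadec-14-en-1-yn-1-yl]lithium | [Li]C#CCCCCCCCCCCCC=Cc1cc(OCc2ccccc2)c(C)c(OCc2ccccc2)c1 | intermediate (not isolated)
12 | lithium 1-[15-(3,5-bis(benzyloxy)-4-methylphenyl)pentadec-14-en-1-yn-1-yl]-2,3-dimethoxy-4-oxocyclobut-2-en-1-olate, racemic | [Li+].COC1=C(OC)C([O-])(C#CCCCCCCCCCCCC=Cc2cc(OCc3ccccc3)c(C)c(OCc3ccccc3)c2)C1=O | intermediate (not isolated)
13 | 4-[15-(3,5-bis(benzyloxy)-4-methylphenyl)pentadec-14-en-1-yn-1-yl]-2,3-dimethoxy-4-[(trimethylsilyl)oxy]cyclobut-2-en-1-one, racemic | COC1=C(OC)C(O[Si](C)(C)C)(C#CCCCCCCCCCCCC=Cc2cc(OCc3ccccc3)c(C)c(OCc3ccccc3)c2)C1=O | intermediate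
14 | lithium 4-[15-(3,5-bis(benzyloxy)-4-methylphenyl)pentadec-14-en-1-yn-1-yl]-2,3-dimethoxy-1-methyl-4-[(trimethylsilyl)oxy]cyclobut-2-en-1-olate, racemic, diastereomer mixture | [Li+].COC1=C(OC)C(C)([O-])C1(O[Si](C)(C)C)C#CCCCCCCCCCCCC=Cc2cc(OCc3ccccc3)c(C)c(OCc3ccccc3)c2 | intermediate (not isolated)
15 | 4-[15-(3,5-bis(benzyloxy)-4-methylphenyl)pentadec-14-en-1-yn-1-yl]-2,3-dimethoxy-1-methyl-4-[(trimethylsilyl)oxy]cyclobut-2-en-1-yl trifluoroacetate, racemic, diastereomer mixture | COC1=C(OC)C(C)(OC(=O)C(F)(F)F)C1(O[Si](C)(C)C)C#CCCCCCCCCCCCC=Cc2cc(OCc3ccccc3)c(C)c(OCc3ccccc3)c2 | intermediate (not isolated)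
16 | 4-[15-(3,5-bis(benzyloxy)-4-methylphenyl)pentadec-14-en-1-yn-1-yl]-2-methoxy-3-methyl-4-[(trimethylsilyl)oxy]cyclobut-2-en-1-one, racemic | COC1=C(C)C(O[Si](C)(C)C)(C#CCCCCCCCCCCCC=Cc2cc(OCc3ccccc3)c(C)c(OCc3ccccc3)c2)C1=O | intermediate (not isolated)
17 | 4-[15-(3,5-bis(benzyloxy)-4-methylphenyl)pentadec-14-en-1-yn-1-yl]-4-hydroxy-2-methoxy-3-methylcyclobut-2-en-1-one, racemic | COC1=C(C)C(O)(C#CCCCCCCCCCCCC=Cc2cc(OCc3ccccc3)c(C)c(OCc3ccccc3)c2)C1=O | intermediate
18 | 19-[3,5-bis(benzyloxy)-4-methylphenyl]-4-hydroxy-2-methoxy-3-methylnonadeca-1,3,18-trien-5-yn-1-one, hydroxyl trans to the ketene-bearing carbon across C3=C4 | O=C=C(OC)\C(C)=C(\O)C#CCCCCCCCCCCCC=Cc1cc(OCc2ccccc2)c(C)c(OCc2ccccc2)c1 | intermediate (not isolated)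
19 | 2-methoxy-3-methyl-6-[13-(3,5-bis(benzyloxy)-4-methylphenyl)tridec-12-en-1-yl]-1,4-benzoquinone, E/Z mixture | COC1=C(C)C(=O)C=C(CCCCCCCCCCCC=Cc2cc(OCc3ccccc3)c(C)c(OCc3ccccc3)c2)C1=O | intermediate
20 | 2-methoxy-3-methyl-6-[13-(3,5-dihydroxy-4-methylphenyl)tridecyl]benzene-1,4-diol | COc1c(C)c(O)cc(CCCCCCCCCCCCCc2cc(O)c(C)c(O)c2)c1O | intermediate
21 | 2-hydroxy-3-methyl-6-[13-(5-methoxy-4-methyl-3,6-dioxocyclohexa-1,4-dien-1-yl)tridecyl]-1,4-benzoquinone | COC1=C(C)C(=O)C=C(CCCCCCCCCCCCCC2=CC(=O)C(C)=C(O)C2=O)C1=O | intermediate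
22 | 3-[13-(2,3,5,6-tetraacetoxy-4-methylphenyl)tridecyl]-5-methoxy-6-methylbenzene-1,2,4-triyl triacetate | COc1c(C)c(OC(C)=O)c(OC(C)=O)c(CCCCCCCCCCCCCc2c(OC(C)=O)c(OC(C)=O)c(C)c(OC(C)=O)c2OC(C)=O)c1OC(C)=O | intermediate
23 | 3-[13-(2,3,5,6-tetrahydroxy-4-methylphenyl)tridecyl]-5-methoxy-6-methylbenzene-1,2,4-triol | COc1c(C)c(O)c(O)c(CCCCCCCCCCCCCc2c(O)c(O)c(C)c(O)c2O)c1O | intermediate (not isolated)
24 | 2,5-dihydroxy-3-[13-(2-hydroxy-5-methoxy-4-methyl-3,6-dioxocyclohexa-1,4-dien-1-yl)tridecyl]-6-methyl-1,4-benzoquinone | COC1=C(C)C(=O)C(O)=C(CCCCCCCCCCCCCC2=C(O)C(=O)C(C)=C(O)C2=O)C1=O | target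

**Step count and risks**

Total: 13 steps. Longest linear sequence: 11 steps (1, 2, 3, 6, 7, 8, 9, 10, 11, 12, 13) from 3,5-dihydroxy-4-methylbenzoic acid; steps 4 and 5 form the side branch.

Step 12 (most likely to fail). Conjugate acetoxylation of ring A may be slow or incomplete because its enone sits beside a vinylogous ester, or the enol methyl ether may be cleaved by the acid, so that mixtures of partly oxygenated material result. The fallback sets out from 21 and gives ring A its hydroxyl by a different reaction, leaving ring B as the only ring to be acetoxylated. t-BuOOH and DBU in CH2Cl2 at 0 °C should epoxidise the alkyl/hydrogen double bond of ring A by nucleophilic epoxidation, while ring B is present as its unreactive enolate salt, to give racemic 1-[13-(5-hydroxy-4-methyl-3,6-dioxocyclohexa-1,4-dien-1-yl)tridecyl]-3-methoxy-4-methyl-7-oxabicyclo[4.1.0]hept-3-ene-2,5-dione F1. Cold concentrated H2SO4 isomerises the epoxy-diketone, which carries an epoxide hydrogen, to 2-hydroxy-3-[13-(5-hydroxy-4-methyl-3,6-dioxocyclohexa-1,4-dien-1-yl)tridecyl]-5-methoxy-6-methyl-1,4-benzoquinone F2. Ac2O with catalytic H2SO4 then acetoxylates ring B alone and merely O-acetylates the fully substituted ring A, giving 3-[13-(2-acetoxy-5-methoxy-4-methyl-3,6-dioxocyclohexa-1,4-dien-1-yl)tridecyl]-6-methylbenzene-1,2,4,5-tetrayl tetraacetate F3. The conditions of step 13 convert F3, through 2-hydroxy-5-methoxy-6-methyl-3-[13-(2,3,5,6-tetrahydroxy-4-methylphenyl)tridecyl]-1,4-benzoquinone F4, into 24, where the route is rejoined.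

Step 8. The trimethylsilyl group may migrate to the neighbouring new alkoxide, or be lost early, so that ionisation takes place at the alkynyl carbinol carbon and methyl and carbonyl end up interchanged. The fallback sets out from alkoxide 12 of step 7 and uses a silyl ether that resists migration, an aqueous-acid transposition without anhydride, and a separate fluoride deprotection. Quenching 12 with t-BuMe2SiOSO2CF3 should give 4-[15-(3,5-bis(benzyloxy)-4-methylphenyl)pentadec-14-en-1-yn-1-yl]-4-[(tert-butyldimethylsilyl)oxy]-2,3-dimethoxycyclobut-2-en-1-one F5. Methyllithium at −78 °C gives lithium 4-[15-(3,5-bis(benzyloxy)-4-methylphenyl)pentadec-14-en-1-yn-1-yl]-4-[(tert-butyldimethylsilyl)oxy]-2,3-dimethoxy-1-methylcyclobut-2-en-1-olate F6. Work-up with cold 1 M HCl, under which only the free tertiary allylic alcohol can ionise, gives 4-[15-(3,5-bis(benzyloxy)-4-methylphenyl)pentadec-14-en-1-yn-1-yl]-4-[(tert-butyldimethylsilyl)oxy]-2-methoxy-3-methylcyclobut-2-en-1-one F7. HF·pyridine in THF then releases 17, where the route is rejoined.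

Step 11. Phenoxyl radicals of ring B may couple, or the hydroxyquinone may condense through its free ring position in the aqueous radical medium. The fallback sets out from 20 and introduces the para oxygen by electrophilic substitution and hydrolysis instead of a radical oxidant. NaNO2 in aqueous acetic acid at 0 °C re-oxidises ring A and nitrosates ring B para to a hydroxyl, giving 2-methoxy-3-methyl-6-[13-(3,5-dihydroxy-4-methyl-2-nitrosophenyl)tridecyl]-1,4-benzoquinone F8. Na2S2O4 reduces the nitroso group and ring A to 6-[13-(2-amino-3,5-dihydroxy-4-methylphenyl)tridecyl]-2-methoxy-3-methylbenzene-1,4-diol F9. FeCl3 in dilute HCl oxidises both rings and the nitrogen is hydrolysed off, which rejoins the route at 21.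

**Further compounds**

F1 | step 12 | 1-[13-(5-hydroxy-4-methyl-3,6-dioxocyclohexa-1,4-dien-1-yl)tridecyl]-3-methoxy-4-methyl-7-oxabicyclo[4.1.0]hept-3-ene-2,5-dione, racemic, cis ring fusion | COC1=C(C)C(=O)C2OC2(CCCCCCCCCCCCCC3=CC(=O)C(C)=C(O)C3=O)C1=O
F2 | step 12 | 2-hydroxy-3-[13-(5-hydroxy-4-methyl-3,6-dioxocyclohexa-1,4-dien-1-yl)tridecyl]-5-methoxy-6-methyl-1,4-benzoquinone | COC1=C(C)C(=O)C(O)=C(CCCCCCCCCCCCCC2=CC(=O)C(C)=C(O)C2=O)C1=O
F3 | step 12 | 3-[13-(2-acetoxy-5-methoxy-4-methyl-3,6-dioxocyclohexa-1,4-dien-1-yl)tridecyl]-6-methylbenzene-1,2,4,5-tetrayl tetraacetate | COC1=C(C)C(=O)C(OC(C)=O)=C(CCCCCCCCCCCCCc2c(OC(C)=O)c(OC(C)=O)c(C)c(OC(C)=O)c2OC(C)=O)C1=O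
F4 | step 12 | 2-hydroxy-5-methoxy-6-methyl-3-[13-(2,3,5,6-tetrahydroxy-4-methylphenyl)tridecyl]-1,4-benzoquinone | COC1=C(C)C(=O)C(O)=C(CCCCCCCCCCCCCc2c(O)c(O)c(C)c(O)c2O)C1=O
F5 | step 8 | 4-[15-(3,5-bis(benzyloxy)-4-methylphenyl)pentadec-14-en-1-yn-1-yl]-4-[(tert-butyldimethylsilyl)oxy]-2,3-dimethoxycyclobut-2-en-1-one, racemic | COC1=C(OC)C(O[Si](C)(C)C(C)(C)C)(C#CCCCCCCCCCCCC=Cc2cc(OCc3ccccc3)c(C)c(OCc3ccccc3)c2)C1=O
F6 | step 8 | lithium 4-[15-(3,5-bis(benzyloxy)-4-methylphenyl)pentadec-14-en-1-yn-1-yl]-4-[(tert-butyldimethylsilyl)oxy]-2,3-dimethoxy-1-methylcyclobut-2-en-1-olate, racemic, diastereomer mixture | [Li+].COC1=C(OC)C(C)([O-])C1(O[Si](C)(C)C(C)(C)C)C#CCCCCCCCCCCCC=Cc2cc(OCc3ccccc3)c(C)c(OCc3ccccc3)c2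
F7 | step 8 | 4-[15-(3,5-bis(benzyloxy)-4-methylphenyl)pentadec-14-en-1-yn-1-yl]-4-[(tert-butyldimethylsilyl)oxy]-2-methoxy-3-methylcyclobut-2-en-1-one, racemic | COC1=C(C)C(O[Si](C)(C)C(C)(C)C)(C#CCCCCCCCCCCCC=Cc2cc(OCc3ccccc3)c(C)c(OCc3ccccc3)c2)C1=O
F8 | step 11 | 2-methoxy-3-methyl-6-[13-(3,5-dihydroxy-4-methyl-2-nitrosophenyl)tridecyl]-1,4-benzoquinone | COC1=C(C)C(=O)C=C(CCCCCCCCCCCCCc2cc(O)c(C)c(O)c2N=O)C1=O
F9 | step 11 | 6-[13-(2-amino-3,5-dihydroxy-4-methylphenyl)tridecyl]-2-methoxy-3-methylbenzene-1,4-diol | COc1c(C)c(O)cc(CCCCCCCCCCCCCc2cc(O)c(C)c(O)c2N)c1O
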